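**Plan**
- Retrosynthetic cuts, in this order: the nine O–benzyl bonds; C4'–C4a' of the lower pyran ring F (epoxide/arene ring closure); the O1'–C2' ether (Mitsunobu); the C4–C8' interflavan bond (silicon-tethered Friedel–Crafts).
- Forward: rings A, B, C are bought as (+)-dihydrorobinetin and turned into a C4 electrophile. Ring D (3,5-dibenzyloxyphenol) is tied to O3 through silicon and joined to C4. The C2'–C4' epoxide chain with ring E is hung on O1'. Ring F closes last, then debenzylation.
- Enabling feature: in ring D, C8' already carries the upper flavan, so C4a' is the only free carbon ortho to O1'. It is flanked by O1' and O5' and para to O7', so the closure can only give the 4→8-linked flavan.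
- Stereochemistry: C2 and C3 are bought. C4 is relayed from C3 by the O3–Si–O tether (cis delivery). C2' and C3' come from one titanium–tartrate kinetic resolution; C2' is inverted in the Mitsunobu step and C3' is retained in the ring closure.

Key step: step 9

Remark: primed locants denote the lower unit (rings D, E, F). Compounds 4, 6 and 7 are used as mixtures of C4 epimers because both ionise to the same cation in step 5, and 11 is racemic.

**Step 1**
Reactants: 1 (+)-dihydrorobinetin
Product: 2 (2R,3R)-7-(benzyloxy)-3-hydroxy-2-[3,4,5-tris(benzyloxy)phenyl]chroman-4-one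
Conditions: BnBr, K2CO3, DMF, rt, argon
Reagents that add atoms: benzyl bromide, BrCc1ccccc1
Why: Williamson etherification in which carbonate deprotonates only the four phenols, so the aliphatic 3-OH stays free and the bought trans stereocenters C2 and C3 are not touched under these mild, air-free conditions.

**Step 2**
Reactants: 2 (2R,3R)-7-(benzyloxy)-3-hydroxy-2-[3,4,5-tris(benzyloxy)phenyl]chroman-4-one
Product: 3 (2R,3S,4R)-7-(benzyloxy)-2-[3,4,5-tris(benzyloxy)phenyl]chromane-3,4-diol
Conditions: NaBH4, THF/EtOH, 0 °C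
Reagents that add atoms: none
Why: Borohydride reduction of the dihydroflavonol ketone, which should give the 2,3-trans-3,4-trans diol (the C4 configuration is erased again in step 5).

**Step 3**
Reactants: 3 (2R,3S,4R)-7-(benzyloxy)-2-[3,4,5-tris(benzyloxy)phenyl]chromane-3,4-diol
Product: 4 (2R,3S)-7-(benzyloxy)-4-methoxy-2-[3,4,5-tris(benzyloxy)phenyl]chroman-3-ol (both C4 epimers)
Conditions: MeOH/CH2Cl2, PPTS (cat.), rt
Reagents that add atoms: methanol, CO
Why: Acid-catalysed SN1 solvolysis in which only the C4 hydroxyl, benzylic and para to the 7-benzyloxy group, ionises and is captured by methanol, which distinguishes O4 from O3 and stores the C4 electrophile as a stable ether.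

**Step 4**
Reactants: 4 (2R,3S)-7-(benzyloxy)-4-methoxy-2-[3,4,5-tris(benzyloxy)phenyl]chroman-3-ol; 5 3,5-bis(benzyloxy)phenol
Product: 7 (2R,3S)-7-(benzyloxy)-3-{[3,5-bis(benzyloxy)phenoxy](diisopropyl)silyloxy}-4-methoxy-2-[3,4,5-tris(benzyloxy)phenyl]chromane (both C4 epimers), via chlorosilyl ether 6 (not isolated)
Conditions: iPr2SiCl2 (excess), imidazole, CH2Cl2, 0 °C to rt; evaporate excess silane; then 5, imidazole, DMAP (cat.), DMF, rt
Reagents that add atoms: dichlorodiisopropylsilane, CC(C)[Si](Cl)(Cl)C(C)C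
Why: Stepwise silylation (temporary silicon connection) in which the hindered 3-OH takes one chloride of the excess dichlorosilane and the phenol then displaces the second, giving the unsymmetrical bis-ether without touching a stereocenter.

**Step 5**
Reactants: 7 (2R,3S)-7-(benzyloxy)-3-{[3,5-bis(benzyloxy)phenoxy](diisopropyl)silyloxy}-4-methoxy-2-[3,4,5-tris(benzyloxy)phenyl]chromane
Product: 9 3,5-bis(benzyloxy)-2-{(2R,3S,4R)-7-(benzyloxy)-3-hydroxy-2-[3,4,5-tris(benzyloxy)phenyl]chroman-4-yl}phenol, via cyclic siloxane 8 (not isolated)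
Conditions: TMSOTf (cat.), CH2Cl2 (high dilution), −78 to −40 °C; Et3N; then TBAF, AcOH, THF, 0 °C
Reagents that add atoms: none
Why: Proposed new method: TMSOTf ionises the C4–OMe bond to the benzylic cation stabilised by O1 and the 7-benzyloxy group, and the silicon-tethered trioxygenated ring attacks C4 through a seven-membered transition state. The three-atom O3–Si–O tether can only deliver an ortho carbon of the tethered oxygen, along the axial trajectory on the face of O3, so the new bond should be 3,4-cis (4β) and ortho to the oxygen that becomes O1'; fluoride then removes the tether. The closest known reaction types are the Lewis-acid flavan-4-yl arylation of phloroglucinol-type arenes and its intramolecular variant through a linker on O3, which gives 3,4-cis interflavan bonds.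

**Step 6**
Reactants: 10 3,4,5-tris(benzyloxy)benzaldehyde
Product: 11 rac-1-[3,4,5-tris(benzyloxy)phenyl]prop-2-en-1-ol
Conditions: CH2=CHMgBr, THF, −78 to 0 °C; then H2O
Reagents that add atoms: vinylmagnesium bromide, C=C[Mg]Br
Why: Grignard addition to the aldehyde gives the racemic secondary allylic alcohol needed for the resolution.

**Step 7**
Reactants: 11 rac-1-[3,4,5-tris(benzyloxy)phenyl]prop-2-en-1-ol
Product: 12 (S)-[(2R)-oxiran-2-yl][3,4,5-tris(benzyloxy)phenyl]methanol (erythro)
Conditions: Ti(OiPr)4 (cat.), L-(+)-diisopropyl tartrate, tBuOOH (0.6 equiv), 4 Å MS, CH2Cl2, −20 °C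
Reagents that add atoms: tert-butyl hydroperoxide, CC(C)(C)OO
Why: Sharpless kinetic resolution, in which the titanium–L-(+)-tartrate catalyst epoxidises the (R)-enantiomer fast on the face that gives the erythro epoxy alcohol, setting the future C2' and C3' in one catalytic event while (S)-11 stays behind and is separated.

**Step 8**
Reactants: 9 3,5-bis(benzyloxy)-2-{(2R,3S,4R)-7-(benzyloxy)-3-hydroxy-2-[3,4,5-tris(benzyloxy)phenyl]chroman-4-yl}phenol; 12 (S)-[(2R)-oxiran-2-yl][3,4,5-tris(benzyloxy)phenyl]methanol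
Product: 13 (2R,3S,4R)-7-(benzyloxy)-4-{2,4-bis(benzyloxy)-6-[(R)-[(2R)-oxiran-2-yl][3,4,5-tris(benzyloxy)phenyl]methoxy]phenyl}-2-[3,4,5-tris(benzyloxy)phenyl]chroman-3-ol
Conditions: PPh3, DIAD, toluene, 0 °C to rt
Reagents that add atoms: none
Why: Mitsunobu etherification in which the phenoxide displaces the activated carbinol by SN2 with inversion, turning the erythro (S)-alcohol into the threo (R)-ether at C2'; the upper 3-OH is shielded by two aryl-bearing neighbours and cannot be displaced internally because O1' lies on its own face.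

**Step 9**
Reactants: 13 (2R,3S,4R)-7-(benzyloxy)-4-{2,4-bis(benzyloxy)-6-[(R)-[(2R)-oxiran-2-yl][3,4,5-tris(benzyloxy)phenyl]methoxy]phenyl}-2-[3,4,5-tris(benzyloxy)phenyl]chroman-3-ol
Product: 14 (2R,3S,4R)-7-(benzyloxy)-4-{(2R,3R)-5,7-bis(benzyloxy)-3-hydroxy-2-[3,4,5-tris(benzyloxy)phenyl]chroman-8-yl}-2-[3,4,5-tris(benzyloxy)phenyl]chroman-3-ol
Conditions: HFIP/CH2Cl2 (high dilution), 0 °C to rt
Reagents that add atoms: none
Why: Hydrogen bonding from HFIP polarises the terminal epoxide, C4a' of ring D attacks the epoxide CH2 (C4') in an SN2-like Friedel–Crafts alkylation, and loss of the proton from the arenium ion restores ring D and leaves O3' as the free hydroxyl. The closest known reaction type is the intramolecular Friedel–Crafts epoxy–arene cyclisation of aryl glycidyl ethers to 3-chromanols under fluorinated-alcohol or Lewis-acid promotion. Ring F closes in the 6-endo-tet mode (attack at the distal epoxide carbon); the 5-exo mode at C3' is disfavoured because that carbon is more hindered, inductively deactivated by the adjacent C2'–O1' bond and badly aligned for backside attack by an ortho carbon. No new stereocenter is formed: the C3'–O bond is not broken, so C3' keeps the configuration from step 7, C2' keeps that from step 8, and the threo epoxy ether maps onto the 2,3-cis ring of the epigallocatechin unit. The step needs site selectivity on ring D and chemoselectivity against ionisation of the benzylic C2'–O1' ether. The first is secured because C8' is blocked by the upper flavan, so C4a' (ortho to O1' and O5', para to O7') is the only carbon that can reach C4' and only the 4→8-linked dimer can form; the second by the Lewis-acid-free medium and low temperature, while the 5-deoxy upper unit keeps the interflavan bond acid-stable.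

**Step 10**
Reactants: 14 (2R,3S,4R)-7-(benzyloxy)-4-{(2R,3R)-5,7-bis(benzyloxy)-3-hydroxy-2-[3,4,5-tris(benzyloxy)phenyl]chroman-8-yl}-2-[3,4,5-tris(benzyloxy)phenyl]chroman-3-ol
Product: 15 robinetinidol-(4β→8)-epigallocatechin, (2R,3S,4R)-2-(3,4,5-trihydroxyphenyl)-4-[(2R,3R)-3,5,7-trihydroxy-2-(3,4,5-trihydroxyphenyl)chroman-8-yl]chromane-3,7-diol
Conditions: H2 (1 atm), Pd(OH)2/C, THF/MeOH/H2O, rt, argon work-up
Reagents that add atoms: none
Why: Catalytic hydrogenolysis should cleave all nine benzyl ethers under neutral conditions that leave the cyclic benzylic C–O bonds, the interflavan bond and all five stereocenters intact.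

**Compound list**
1 | (+)-dihydrorobinetin, (2R,3R)-3,7-dihydroxy-2-(3,4,5-trihydroxyphenyl)chroman-4-one | Oc1ccc2c(c1)O[C@H](c1cc(O)c(O)c(O)c1)[C@@H](O)C2=O | starting material
2 | (2R,3R)-7-(benzyloxy)-3-hydroxy-2-[3,4,5-tris(benzyloxy)phenyl]chroman-4-one | c3ccccc3COc1ccc2c(c1)O[C@H](c4cc(OCc5ccccc5)c(OCc5ccccc5)c(OCc5ccccc5)c4)[C@@H](O)C2=O | intermediate
3 | (2R,3S,4R)-7-(benzyloxy)-2-[3,4,5-tris(benzyloxy)phenyl]chromane-3,4-diol | c3ccccc3COc1ccc2c(c1)O[C@H](c4cc(OCc5ccccc5)c(OCc5ccccc5)c(OCc5ccccc5)c4)[C@@H](O)[C@@H]2O | intermediate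
4 | (2R,3S)-7-(benzyloxy)-4-methoxy-2-[3,4,5-tris(benzyloxy)phenyl]chroman-3-ol, C4 epimers | c3ccccc3COc1ccc2c(c1)O[C@H](c4cc(OCc5ccccc5)c(OCc5ccccc5)c(OCc5ccccc5)c4)[C@@H](O)C2OC | intermediate
5 | 3,5-bis(benzyloxy)phenol | Oc1cc(OCc2ccccc2)cc(OCc2ccccc2)c1 | starting material
6 | 3-O-[chloro(diisopropyl)silyl] ether of 4, C4 epimers | c3ccccc3COc1ccc2c(c1)O[C@H](c4cc(OCc5ccccc5)c(OCc5ccccc5)c(OCc5ccccc5)c4)[C@@H](O[Si](Cl)(C(C)C)C(C)C)C2OC | intermediate (not isolated)
7 | (2R,3S)-7-(benzyloxy)-3-{[3,5-bis(benzyloxy)phenoxy](diisopropyl)silyloxy}-4-methoxy-2-[3,4,5-tris(benzyloxy)phenyl]chromane, C4 epimers | c3ccccc3COc1ccc2c(c1)O[C@H](c4cc(OCc5ccccc5)c(OCc5ccccc5)c(OCc5ccccc5)c4)[C@@H](O[Si](C(C)C)(C(C)C)Oc6cc(OCc7ccccc7)cc(OCc7ccccc7)c6)C2OC | intermediate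
8 | cyclic siloxane: (2R,3S,4R)-flavan whose O3 and the ring D oxygen ortho to the new C4–aryl bond are bridged by Si(iPr)2 (seven-membered ring, cis-fused at C3–C4) | c3ccccc3COc1ccc2c(c1)O[C@H](c4cc(OCc5ccccc5)c(OCc5ccccc5)c(OCc5ccccc5)c4)[C@@H](O[Si]6(C(C)C)C(C)C)[C@H]2c7c(O6)cc(OCc8ccccc8)cc7OCc8ccccc8 | intermediate (not isolated)
9 | 3,5-bis(benzyloxy)-2-{(2R,3S,4R)-7-(benzyloxy)-3-hydroxy-2-[3,4,5-tris(benzyloxy)phenyl]chroman-4-yl}phenol | c3ccccc3COc1ccc2c(c1)O[C@H](c4cc(OCc5ccccc5)c(OCc5ccccc5)c(OCc5ccccc5)c4)[C@@H](O)[C@H]2c6c(O)cc(OCc7ccccc7)cc6OCc7ccccc7 | intermediate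
10 | 3,4,5-tris(benzyloxy)benzaldehyde | O=Cc1cc(OCc2ccccc2)c(OCc2ccccc2)c(OCc2ccccc2)c1 | starting material
11 | rac-1-[3,4,5-tris(benzyloxy)phenyl]prop-2-en-1-ol | C=CC(O)c1cc(OCc2ccccc2)c(OCc2ccccc2)c(OCc2ccccc2)c1 | intermediate
12 | (S)-[(2R)-oxiran-2-yl][3,4,5-tris(benzyloxy)phenyl]methanol | O[C@@H](c1cc(OCc2ccccc2)c(OCc2ccccc2)c(OCc2ccccc2)c1)[C@H]1CO1 | intermediate
13 | (2R,3S,4R)-7-(benzyloxy)-4-{2,4-bis(benzyloxy)-6-[(R)-[(2R)-oxiran-2-yl][3,4,5-tris(benzyloxy)phenyl]methoxy]phenyl}-2-[3,4,5-tris(benzyloxy)phenyl]chroman-3-ol | c3ccccc3COc1ccc2c(c1)O[C@H](c4cc(OCc5ccccc5)c(OCc5ccccc5)c(OCc5ccccc5)c4)[C@@H](O)[C@H]2c6c(OCc7ccccc7)cc(OCc7ccccc7)cc6O[C@H](c8cc(OCc9ccccc9)c(OCc9ccccc9)c(OCc9ccccc9)c8)[C@H]1CO1 | intermediate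
14 | (2R,3S,4R)-7-(benzyloxy)-4-{(2R,3R)-5,7-bis(benzyloxy)-3-hydroxy-2-[3,4,5-tris(benzyloxy)phenyl]chroman-8-yl}-2-[3,4,5-tris(benzyloxy)phenyl]chroman-3-ol | c3ccccc3COc1ccc2c(c1)O[C@H](c4cc(OCc5ccccc5)c(OCc5ccccc5)c(OCc5ccccc5)c4)[C@@H](O)[C@H]2c6c(OCc7ccccc7)cc(OCc7ccccc7)c7c6O[C@H](c8cc(OCc9ccccc9)c(OCc9ccccc9)c(OCc9ccccc9)c8)[C@H](O)C7 | intermediate
15 | robinetinidol-(4β→8)-epigallocatechin | Oc1ccc2c(c1)O[C@H](c1cc(O)c(O)c(O)c1)[C@@H](O)[C@H]2c1c(O)cc(O)c2c1O[C@H](c1cc(O)c(O)c(O)c1)[C@H](O)C2 | target

**Totals**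
Total step count: 10. Longest linear sequence: 8 steps (steps 1, 2, 3, 4, 5, 8, 9, 10); steps 6 and 7 make the side fragment.

**Steps most likely to fail**

Step 5 (Proposed new method). The seven-membered tethered transition state may be too slow. Intermolecular alkylation at the carbon para to the silylated oxygen of a second molecule, or acid cleavage of the aryl–O–Si link, could then take over, and facial delivery could be less strict than argued. The fallback uses known chemistry and drops the tether. It sets out from 4 and couples it directly with an excess of 5 under TMSOTf or BF3·OEt2 in CH2Cl2 at −78 °C, the classical Lewis-acid flavan-4-yl arylation of a phloroglucinol-type phenol. This should give 9 together with its C4 epimer and the isomer alkylated para to the free hydroxyl, from which 9 would be separated by chromatography. It comes back to the route at 9 and makes no new compound (F0).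

Step 8. The alkoxyphosphonium intermediate may ionise at the electron-rich benzylic carbon, which would erode the configuration at C2'. SN2 attack by the phenol, hindered by its ortho flavanyl group, may also be so slow that alkylation of the hydrazide wins. The fallback moves the etherification to the unhindered phenol and gives up tether control. It sets out from 5 and 12: Mitsunobu coupling should give 1,3-bis(benzyloxy)-5-{(R)-[(2R)-oxiran-2-yl][3,4,5-tris(benzyloxy)phenyl]methoxy}benzene F1, and the HFIP ring closure of step 9 on this simpler ether should give 5,7,3',4',5'-penta-O-benzyl-(−)-epigallocatechin F2. F2 is then coupled with 4 under TMSOTf in CH2Cl2 at low temperature, where the 5,7-dibenzylated flavan-3-ol is known to react preferentially at C8. The 4β isomer would be separated from its C4 epimer and any C6-linked material, and the route is rejoined at 14.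

Step 9. Acid-promoted ionisation of the benzylic C2'–O1' ether could cause loss or epimerisation at C2'. Hydride-shift rearrangement or solvolysis of the epoxide, or 5-exo opening, could also compete with the 6-endo closure. The fallback abandons the de novo ring construction for the classical biomimetic condensation. It sets out from 1: NaBH4 reduction in ethanol should give (+)-leucorobinetinidin F3. F3 is condensed with commercial (−)-epigallocatechin in dilute aqueous HCl at rt, by capture of the flavan-4-yl cation. The target would be separated from its 4α and C6-linked isomers on Sephadex LH-20, and the route is rejoined at 15.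

**Further compounds**
F0 | step 5 | none | none
F1 | step 8 | 1,3-bis(benzyloxy)-5-{(R)-[(2R)-oxiran-2-yl][3,4,5-tris(benzyloxy)phenyl]methoxy}benzene | c1ccccc1COc1cc(OCc2ccccc2)cc(c1)O[C@H](c1cc(OCc2ccccc2)c(OCc2ccccc2)c(OCc2ccccc2)c1)[C@H]1CO1
F2 | step 8 | 5,7,3',4',5'-penta-O-benzyl-(−)-epigallocatechin | c1ccccc1COc1cc(OCc2ccccc2)c2c(c1)O[C@H](c1cc(OCc3ccccc3)c(OCc3ccccc3)c(OCc3ccccc3)c1)[C@H](O)C2
F3 | step 9 | (+)-leucorobinetinidin, (2R,3S,4R)-2-(3,4,5-trihydroxyphenyl)chromane-3,4,7-triol | Oc1ccc2c(c1)O[C@H](c1cc(O)c(O)c(O)c1)[C@@H](O)[C@@H]2O
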